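Everything rests on opening the 2,6-dimethoxycyclohexa-2,5-dienone ring at the bond from the spiro carbon to one vinylic CH and at the CH=C(OMe) bond on the other side: a Robinson-type spiroannulation. An α-aryl aldehyde, the benzo[7]annulene-5-carbaldehyde that already carries C7-Me, C8-Me and C9-OH, takes up 1,3-dimethoxybut-3-en-2-one; Michael addition creates the quaternary C5 and aldol condensation closes the six-membered ring in the same flask. The step exploits the local mirror symmetry of the dienone ring (C2′/C6′, C3′/C5′), which makes spiro C5 non-stereogenic, so both C5 epimers of the aldehyde converge, while the MeO–C–C(=O)–C–OMe array arrives intact. Saegusa dehydrogenation then completes the dienone.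

Key step: step 9

Remark on numbering: benzo[7]annulene locants are used for the target (C5 spiro, C7 and C8 methyl, C9 hydroxyl, primed locants for the six-membered ring); the target is then (7R,8S,9R).
Assumption: the lipase in step 1 follows the Kazlauskas rule for alcohol 1 (the R alcohol is acylated).

Step 1
Reactants: 1 rac-(E)-pent-3-en-2-ol
Product: 2 (S,E)-pent-3-en-2-ol
Conditions: immobilised Candida antarctica lipase B, vinyl acetate (0.6 equiv), MTBE, rt, run past half conversion; unreacted alcohol recovered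
Reagents that add atoms: none
Why: Lipase (serine hydrolase) kinetic resolution by transesterification; the enzyme should acylate the (R)-alcohol, so the alcohol left past half conversion should be the (S)-enantiomer in high enantiomeric purity.

Step 2
Reactants: 2 (S,E)-pent-3-en-2-ol
Product: 3 (S,E)-4-(prop-2-en-1-yloxy)pent-2-ene
Conditions: NaH, allyl bromide, Bu4NI (cat.), THF, 0 °C to rt
Reagents that add atoms: allyl bromide, C=CCBr
Why: Williamson ether synthesis at oxygen; the carbinol stereocentre is not touched.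

Step 3
Reactants: 3 (S,E)-4-(prop-2-en-1-yloxy)pent-2-ene
Product: 5 (2S,3R,4E)-2,3-dimethylhex-4-enal, via propenyl ether 4 (not isolated)
Conditions: [IrCl(C8H14)2]2 (1 mol %), PCy3 (6 mol %), NaBPh4 (4 mol %), CH2Cl2/acetone, rt; then PPh3 (6 mol %), 1,2-dichloroethane, 80 °C
Reagents that add atoms: none
Why: Iridium-catalysed olefin isomerisation–Claisen rearrangement: the catalyst should isomerise only the unhindered O-allyl group to the (E)-propenyl ether 4, and the [3,3] shift through a chair with all three methyl groups equatorial transfers the carbinol configuration to C2 and C3 (syn) and gives the (E)-alkene.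

Step 4
Reactants: 5 (2S,3R,4E)-2,3-dimethylhex-4-enal; 6 3,4,5-trimethoxyphenylmagnesium bromide
Product: 7 (1R,2S,3R,4E)-2,3-dimethyl-1-(3,4,5-trimethoxyphenyl)hex-4-en-1-ol
Conditions: THF/Et2O, −78 °C; aq. NH4Cl
Reagents that add atoms: none
Why: Grignard addition under Felkin–Anh control: the aryl group should attack anti to the branched C3 substituent and set the (1R) carbinol (hydroxyl syn to the C2 methyl); the minor (1S) epimer is removed by chromatography.

Step 5
Reactants: 7 (1R,2S,3R,4E)-2,3-dimethyl-1-(3,4,5-trimethoxyphenyl)hex-4-en-1-ol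
Product: 10 (1R,2S,3R,4E)-1-(2-ethenyl-3,4,5-trimethoxyphenyl)-2,3-dimethylhex-4-en-1-ol, via ortho-lithiated lithium alkoxide 8 (not isolated), via arylzinc chloride 9 (not isolated)
Conditions: n-BuLi (2.5 equiv), TMEDA, Et2O, 0 °C to rt; ZnCl2, THF; vinyl bromide, Pd(PPh3)4 (5 mol %), 50 °C, sealed vessel
Reagents that add atoms: vinyl bromide, C=CBr
Why: Directed ortho-metalation by the lithium alkoxide and the flanking methoxy group (the two ortho positions are equivalent), then transmetalation to zinc and Negishi coupling; no stereocentre is involved.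

Step 6
Reactants: 10 (1R,2S,3R,4E)-1-(2-ethenyl-3,4,5-trimethoxyphenyl)-2,3-dimethylhex-4-en-1-ol
Product: 11 (5R,6S,7R)-1,2,3-trimethoxy-6,7-dimethyl-6,7-dihydro-5H-benzo[7]annulen-5-ol
Conditions: second-generation Grubbs catalyst (5 mol %), CH2Cl2 (5 mM), 40 °C
Reagents that add atoms: none
Why: Ring-closing metathesis of the styrene with the (E)-propenyl group closes the seven-membered ring and expels propene; free alcohols are tolerated and the stereocentres are untouched.

Step 7
Reactants: 11 (5R,6S,7R)-1,2,3-trimethoxy-6,7-dimethyl-6,7-dihydro-5H-benzo[7]annulen-5-ol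
Product: 12 (7R,8S,9R)-9-hydroxy-2,3,4-trimethoxy-7,8-dimethyl-6,7,8,9-tetrahydro-5H-benzo[7]annulene-5-carbaldehyde (both C5 epimers)
Conditions: Rh(acac)(CO)2 (2 mol %), PPh3 (10 mol %), CO/H2 (1:1, 40 bar), toluene, 60 °C
Reagents that add atoms: carbon monoxide, [C-]#[O+]
Why: Rhodium-catalysed hydroformylation: aryl-conjugated alkenes favour the benzylic rhodium alkyl (η3-benzyl stabilisation), so the formyl group should enter at C5; the new C5 centre forms as a mixture, which is harmless because C5 ceases to be stereogenic in step 10.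

Step 8
Reactants: 13 methyl vinyl ether; 14 N,2-dimethoxy-N-methylacetamide
Product: 16 1,3-dimethoxybut-3-en-2-one, via 1-methoxyvinyllithium 15 (not isolated)
Conditions: t-BuLi, THF, −78 to 0 °C; then 14, −78 to 0 °C; aq. NH4Cl
Reagents that add atoms: none
Why: α-Lithiation of the enol ether and acylation by a Weinreb amide; the chelated tetrahedral intermediate stops the addition at the ketone stage, and the mild quench keeps the enol ether.

Step 9
Reactants: 12 (7R,8S,9R)-9-hydroxy-2,3,4-trimethoxy-7,8-dimethyl-6,7,8,9-tetrahydro-5H-benzo[7]annulene-5-carbaldehyde (both C5 epimers); 16 1,3-dimethoxybut-3-en-2-one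
Product: 19 (7R,8S,9R)-9-hydroxy-2,3,3′,4,5′-pentamethoxy-7,8-dimethyl-6,7,8,9-tetrahydrospiro[benzo[7]annulene-5,1′-cyclohex[2]en]-4′-one (diastereomer mixture at C5/C5′), via Michael adduct keto aldehyde 17 (not isolated), via aldol ketol 18 (not isolated)
Conditions: KOH (0.2 equiv), MeOH/THF, 0 °C to rt, then 50 °C
Reagents that add atoms: none
Why: Base-catalysed Robinson annulation: the fully substituted benzylic enolate of 12 (its only α-hydrogen) adds to the unsubstituted β-carbon of enone 16 to make the quaternary C5 (17), the methoxymethyl ketone enolate then attacks the now non-enolisable aldehyde, and ketol 18 dehydrates to the 2-methoxy enone. The closest known reaction type is the Robinson annulation of α-aryl α-branched aldehydes with methyl vinyl ketone to 4,4-disubstituted cyclohex-2-enones. The six-membered ring closes by a 6-(enolendo)-exo-trig aldol, the only mode open, since enolisation on the other side of the ketone could reach the aldehyde only through a four-membered ring. The two new stereocentres (C5 and C5′) form without control and need none, because both lose stereogenicity when step 10 makes the ring symmetric; C7, C8 and C9 are remote from the reacting centres and not epimerisable. The step needs conjugate addition to outrun aldehyde self-condensation and polymerisation of the acceptor, which the single acidic α-hydrogen of 12, the unhindered CH2 terminus of 16 and the catalytic amount of base should secure.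

Step 10
Reactants: 19 (7R,8S,9R)-9-hydroxy-2,3,3′,4,5′-pentamethoxy-7,8-dimethyl-6,7,8,9-tetrahydrospiro[benzo[7]annulene-5,1′-cyclohex[2]en]-4′-one (diastereomer mixture at C5/C5′)
Product: 22 (7R,8S,9R)-9-hydroxy-2,3,3′,4,5′-pentamethoxy-7,8-dimethyl-6,7,8,9-tetrahydrospiro[benzo[7]annulene-5,1′-cyclohexa[2,5]dien]-4′-one (CNP0288561.1), via bis(trimethylsilyl) dienol ether 20 (not isolated), via dienone trimethylsilyl ether 21 (not isolated)
Conditions: LDA (3.2 equiv), TMSCl, THF, −78 °C; Pd(OAc)2 (1.2 equiv), MeCN, rt; K2CO3 (cat.), MeOH, 0 °C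
Reagents that add atoms: none
Why: Ito–Saegusa oxidation: kinetic α′-deprotonation (the γ position is quaternary) and silylation give the 2-silyloxy diene 20 with the alcohol masked as its silyl ether, divalent palladium oxidises it to the cross-conjugated dienone 21, and mild methanolysis frees the C9 hydroxyl; C5 becomes non-stereogenic and C7, C8 and C9 are untouched.

Compound list
1 | rac-(E)-pent-3-en-2-ol | C/C=C/C(C)O | starting material
2 | (S,E)-pent-3-en-2-ol | C[C@H](O)/C=C/C | intermediate
3 | (S,E)-4-(prop-2-en-1-yloxy)pent-2-ene | C[C@H](OCC=C)/C=C/C | intermediate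
4 | (S,E)-4-[(E)-prop-1-en-1-yloxy]pent-2-ene | C[C@H](O/C=C/C)/C=C/C | intermediate
5 | (2S,3R,4E)-2,3-dimethylhex-4-enal | C/C=C/[C@@H](C)[C@H](C)C=O | intermediate
6 | 3,4,5-trimethoxyphenylmagnesium bromide | COc1cc([Mg]Br)cc(OC)c1OC | starting material
7 | (1R,2S,3R,4E)-2,3-dimethyl-1-(3,4,5-trimethoxyphenyl)hex-4-en-1-ol | C/C=C/[C@@H](C)[C@H](C)[C@@H](O)c1cc(OC)c(OC)c(OC)c1 | intermediate
8 | lithium (1R,2S,3R,4E)-1-(2-lithio-3,4,5-trimethoxyphenyl)-2,3-dimethylhex-4-en-1-olate | C/C=C/[C@@H](C)[C@H](C)[C@@H](O[Li])c1cc(OC)c(OC)c(OC)c1[Li] | intermediate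
9 | lithium (1R,2S,3R,4E)-1-[2-(chlorozincio)-3,4,5-trimethoxyphenyl]-2,3-dimethylhex-4-en-1-olate | C/C=C/[C@@H](C)[C@H](C)[C@@H](O[Li])c1cc(OC)c(OC)c(OC)c1[Zn]Cl | intermediate
10 | (1R,2S,3R,4E)-1-(2-ethenyl-3,4,5-trimethoxyphenyl)-2,3-dimethylhex-4-en-1-ol | C/C=C/[C@@H](C)[C@H](C)[C@@H](O)c1cc(OC)c(OC)c(OC)c1C=C | intermediate
11 | (5R,6S,7R)-1,2,3-trimethoxy-6,7-dimethyl-6,7-dihydro-5H-benzo[7]annulen-5-ol | C1=C[C@@H](C)[C@H](C)[C@@H](O)c2cc(OC)c(OC)c(OC)c21 | intermediate
12 | (7R,8S,9R)-9-hydroxy-2,3,4-trimethoxy-7,8-dimethyl-6,7,8,9-tetrahydro-5H-benzo[7]annulene-5-carbaldehyde (both C5 epimers) | O=CC1C[C@@H](C)[C@H](C)[C@@H](O)c2cc(OC)c(OC)c(OC)c21 | intermediate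
13 | methyl vinyl ether | COC=C | starting material
14 | N,2-dimethoxy-N-methylacetamide | COCC(=O)N(C)OC | starting material
15 | 1-methoxyvinyllithium | [Li]C(=C)OC | intermediate
16 | 1,3-dimethoxybut-3-en-2-one | COCC(=O)C(=C)OC | intermediate
17 | (7R,8S,9R)-5-(2,4-dimethoxy-3-oxobutyl)-9-hydroxy-2,3,4-trimethoxy-7,8-dimethyl-6,7,8,9-tetrahydro-5H-benzo[7]annulene-5-carbaldehyde (Michael adduct, diastereomer mixture) | COCC(=O)C(OC)CC1(C=O)C[C@@H](C)[C@H](C)[C@@H](O)c2cc(OC)c(OC)c(OC)c21 | intermediate
18 | (7R,8S,9R)-2′,9-dihydroxy-2,3,3′,4,5′-pentamethoxy-7,8-dimethyl-6,7,8,9-tetrahydrospiro[benzo[7]annulene-5,1′-cyclohexan]-4′-one (aldol, diastereomer mixture) | COC1CC2(C(O)C(OC)C1=O)C[C@@H](C)[C@H](C)[C@@H](O)c1cc(OC)c(OC)c(OC)c12 | intermediate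
19 | (7R,8S,9R)-9-hydroxy-2,3,3′,4,5′-pentamethoxy-7,8-dimethyl-6,7,8,9-tetrahydrospiro[benzo[7]annulene-5,1′-cyclohex[2]en]-4′-one (diastereomer mixture at C5/C5′) | COC1CC2(C=C(OC)C1=O)C[C@@H](C)[C@H](C)[C@@H](O)c1cc(OC)c(OC)c(OC)c12 | intermediate
20 | (7R,8S,9R)-2,3,3′,4,5′-pentamethoxy-7,8-dimethyl-4′,9-bis[(trimethylsilyl)oxy]-6,7,8,9-tetrahydrospiro[benzo[7]annulene-5,1′-cyclohexa[2,4]diene] | COC1=CC2(CC(OC)=C1O[Si](C)(C)C)C[C@@H](C)[C@H](C)[C@@H](O[Si](C)(C)C)c1cc(OC)c(OC)c(OC)c12 | intermediate
21 | (7R,8S,9R)-2,3,3′,4,5′-pentamethoxy-7,8-dimethyl-9-[(trimethylsilyl)oxy]-6,7,8,9-tetrahydrospiro[benzo[7]annulene-5,1′-cyclohexa[2,5]dien]-4′-one | COC1=CC2(C=C(OC)C1=O)C[C@@H](C)[C@H](C)[C@@H](O[Si](C)(C)C)c1cc(OC)c(OC)c(OC)c12 | intermediate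
22 | (7R,8S,9R)-9-hydroxy-2,3,3′,4,5′-pentamethoxy-7,8-dimethyl-6,7,8,9-tetrahydrospiro[benzo[7]annulene-5,1′-cyclohexa[2,5]dien]-4′-one (CNP0288561.1) | COC1=CC2(C=C(OC)C1=O)C[C@@H](C)[C@H](C)[C@@H](O)c1cc(OC)c(OC)c(OC)c12 | target

Total steps: 10. Longest linear sequence: 9 steps (steps 1 to 7, 9 and 10); step 8 is a one-step branch that makes the annulation partner.

Steps most likely to fail

Step 9 (key step). The hindered, doubly ortho-flanked enolate may add too slowly, so that base-induced polymerisation of the acceptor or retro-Michael cleavage takes over. The fallback changes the nucleophile to a preformed enamine and sets out from 12: condensation with pyrrolidine (benzene, molecular sieves, reflux) should give the pyrrolidine enamine of aldehyde 12 F5; this is alkylated at carbon by 16 in MeCN at rt (Stork enamine Michael addition), and aqueous AcOH/NaOAc at 60 °C hydrolyses the iminium ion and closes the ring by aldol condensation, coming back to the route at 19.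

Step 7. Regiocontrol may be lost at the crowded, electron-rich cyclic styrene, so that the formyl group enters at C6 or the alkene stays unreacted. The fallback brings in the formyl carbon before ring closure and sets out from 7: the arylzinc species made as in step 5 is coupled (Pd(PPh3)4, THF, 50 °C) with commercially available 2-bromoallyl tert-butyldimethylsilyl ether to the α-(silyloxymethyl)styrene F1; second-generation Grubbs catalyst closes the ring with loss of propene to the silyl-protected trisubstituted cycloalkene F2; Bu4NF in THF frees the primary allylic alcohol F3; and [Ir(cod)(PCy3)(py)]PF6, activated with H2 and then degassed (THF, rt), isomerises the allylic alcohol to the aldehyde, coming back to the route at 12.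

Step 5. Transmetalation and reductive elimination at the doubly ortho-substituted aryl carbon may be too slow, leading to protonated starting material after work-up. The fallback replaces the cross-coupling by formylation and olefination and sets out from 7: the dilithio species 8 is quenched with DMF to the hydroxy aldehyde, which closes to the lactol F4; Wittig methylenation of its open form with Ph3P=CH2 (2.5 equiv, THF, 0 °C to rt) gives the styrene, coming back to the route at 10.

Further compounds
F1 | step 7 | (1R,2S,3R,4E)-1-[2-(3-{[tert-butyl(dimethyl)silyl]oxy}prop-1-en-2-yl)-3,4,5-trimethoxyphenyl]-2,3-dimethylhex-4-en-1-ol | C/C=C/[C@@H](C)[C@H](C)[C@@H](O)c1cc(OC)c(OC)c(OC)c1C(=C)CO[Si](C)(C)C(C)(C)C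
F2 | step 7 | (5R,6S,7R)-9-({[tert-butyl(dimethyl)silyl]oxy}methyl)-1,2,3-trimethoxy-6,7-dimethyl-6,7-dihydro-5H-benzo[7]annulen-5-ol | CC(C)(C)[Si](C)(C)OCC1=C[C@@H](C)[C@H](C)[C@@H](O)c2cc(OC)c(OC)c(OC)c21
F3 | step 7 | (5R,6S,7R)-9-(hydroxymethyl)-1,2,3-trimethoxy-6,7-dimethyl-6,7-dihydro-5H-benzo[7]annulen-5-ol | OCC1=C[C@@H](C)[C@H](C)[C@@H](O)c2cc(OC)c(OC)c(OC)c21
F4 | step 5 | (3R)-5,6,7-trimethoxy-3-[(2S,3R,4E)-3-methylhex-4-en-2-yl]-1,3-dihydro-2-benzofuran-1-ol (lactol, both C1 epimers) | C/C=C/[C@@H](C)[C@H](C)[C@H]1OC(O)c2c(OC)c(OC)c(OC)cc21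
F5 | step 9 | pyrrolidine enamine of aldehyde 12 (exocyclic C5=CH–N, 7R,8S,9R) | C(=C1C[C@@H](C)[C@H](C)[C@@H](O)c2cc(OC)c(OC)c(OC)c21)N3CCCC3
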